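**Retrosynthetic overview**

- The target comes from its 3-O-methoxymethyl, 7-O-triisopropylsilyl ether, and ring A of that ether is made last by a photo-Wolff/ketene–siloxyalkyne benzannulation.
- The strategy rests on ring A (C4a, C5, C6, C7, C8, C8a): C5–C8 carry OH, prenyl, O, prenyl in unbroken sequence and the C4a–C8a edge is shared with the pyranone ring C. This is the phenol/alkyl/oxygen/alkyl pattern that a vinylketene and an ynol ether deliver; the bonds formed are C8–C8a, C5–C6, C7–C8 and C4a–C5.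
- The diazo ketone carries ring C from comenic acid: C6 bromination, Suzuki–Miyaura coupling with the chromenyl boronate, Weinreb amide, homoprenyl Grignard addition, then diazo transfer.
- The chromene (ring B with its fused dimethylpyran ring D) comes from 4-bromo-2-hydroxybenzaldehyde by Grignard addition and oxa-6π closure; the siloxyalkyne comes from prenyl bromide and ethynylmagnesium bromide by acetylide oxygenation.
- Ring order: ring D, then ring C (bought), then the ring B–ring C bond, then ring A.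

Key step: step 13

Remark on the chemistry: 2H-chromenes open photochemically under UV light, so the photolysis is planned at 420–450 nm, where only the diazo ketone should absorb. Flavone numbering is used for rings A and C. Grignard solutions 2 and 19 are taken as commercial THF solutions.

**Route**

Step 1
Reactants: 1 4-bromo-2-hydroxybenzaldehyde; 2 (2-methylprop-1-en-1-yl)magnesium bromide
Product: 3 5-bromo-2-(1-hydroxy-3-methylbut-2-en-1-yl)phenol (racemic)
Conditions: 2 (2.4 equiv), THF, 0 °C to rt; aq. NH4Cl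
Reagents that add atoms: none
Why: Grignard 1,2-addition to the aldehyde after deprotonation of the phenol by the first equivalent; the aryl bromide does not exchange with an alkenyl Grignard at this temperature, and the new carbinol center is racemic and is lost in step 2.

Step 2
Reactants: 3 5-bromo-2-(1-hydroxy-3-methylbut-2-en-1-yl)phenol
Product: 5 7-bromo-2,2-dimethyl-2H-chromene, via o-quinone methide 4 (not isolated)
Conditions: pyridinium p-toluenesulfonate (10 mol %), toluene, 80 °C
Reagents that add atoms: none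
Why: Acid-catalysed dehydration gives the vinyl o-quinone methide 4, which should close by oxa-6π electrocyclization (dehydrative cyclization of an o-hydroxybenzyl allylic alcohol) to the 2H-chromene with bromine at C7.

Step 3
Reactants: 5 7-bromo-2,2-dimethyl-2H-chromene
Product: 6 2-(2,2-dimethyl-2H-chromen-7-yl)-4,4,5,5-tetramethyl-1,3,2-dioxaborolane
Conditions: B2pin2, Pd(dppf)Cl2 (3 mol %), KOAc, 1,4-dioxane, 90 °C
Reagents that add atoms: bis(pinacolato)diboron, CC1(C)OB(OC1(C)C)B1OC(C)(C)C(C)(C)O1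
Why: Miyaura borylation; zerovalent palladium inserts into the aryl C–Br bond and acetate-assisted transmetalation installs the pinacol boronate without touching the chromene alkene.

Step 4
Reactants: 7 comenic acid
Product: 8 methyl 5-hydroxy-4-oxo-4H-pyran-2-carboxylate
Conditions: MeOH, H2SO4 (cat.), reflux
Reagents that add atoms: methanol, CO
Why: Fischer esterification of the carboxylic acid; the enolic C5 hydroxyl is not etherified under these conditions.

Step 5
Reactants: 8 methyl 5-hydroxy-4-oxo-4H-pyran-2-carboxylate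
Product: 9 methyl 6-bromo-5-hydroxy-4-oxo-4H-pyran-2-carboxylate
Conditions: NBS (1.05 equiv), MeCN, 0 °C to rt
Reagents that add atoms: N-bromosuccinimide, O=C1CCC(=O)N1Br
Why: Electrophilic bromination at C6, the enol β-carbon ortho to the free C5 hydroxyl, while C3 is deactivated by the neighbouring ester (the same site selectivity as in kojic-acid-type 5-hydroxy-4-pyranones).

Step 6
Reactants: 9 methyl 6-bromo-5-hydroxy-4-oxo-4H-pyran-2-carboxylate
Product: 10 methyl 6-bromo-5-(methoxymethoxy)-4-oxo-4H-pyran-2-carboxylate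
Conditions: MOMCl (1.5 equiv), iPr2NEt, CH2Cl2, 0 °C to rt
Reagents that add atoms: chloromethyl methyl ether, COCCl
Why: O-alkylation of the acidic enolic hydroxyl (methoxymethyl ether formation), which masks the chelating 3-hydroxy-4-pyranone unit for the metal-mediated steps.

Step 7
Reactants: 10 methyl 6-bromo-5-(methoxymethoxy)-4-oxo-4H-pyran-2-carboxylate; 6 2-(2,2-dimethyl-2H-chromen-7-yl)-4,4,5,5-tetramethyl-1,3,2-dioxaborolane
Product: 11 methyl 6-(2,2-dimethyl-2H-chromen-7-yl)-5-(methoxymethoxy)-4-oxo-4H-pyran-2-carboxylate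
Conditions: Pd(dppf)Cl2 (5 mol %), CsF (3 equiv), 1,4-dioxane, 80 °C
Reagents that add atoms: none
Why: Suzuki–Miyaura coupling; the C6–Br bond is a vinylogous acyl bromide that adds readily to zerovalent palladium, and anhydrous fluoride activation of the boronate avoids hydrolysis of the ester.

Step 8
Reactants: 11 methyl 6-(2,2-dimethyl-2H-chromen-7-yl)-5-(methoxymethoxy)-4-oxo-4H-pyran-2-carboxylate
Product: 12 6-(2,2-dimethyl-2H-chromen-7-yl)-N-methoxy-5-(methoxymethoxy)-N-methyl-4-oxo-4H-pyran-2-carboxamide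
Conditions: MeNH(OMe)·HCl (1.5 equiv), iPrMgCl (3.0 equiv), THF, −20 °C (magnesium amide pre-formed, then 11)
Reagents that add atoms: N,O-dimethylhydroxylamine hydrochloride, CNOC.Cl
Why: Direct aminolysis of the electron-poor ester by the pre-formed chloromagnesium amide (Weinreb amide formation); the amide nucleophile is a secondary amine and cannot convert the pyranone into a pyridone.

Step 9
Reactants: 12 6-(2,2-dimethyl-2H-chromen-7-yl)-N-methoxy-5-(methoxymethoxy)-N-methyl-4-oxo-4H-pyran-2-carboxamide; 13 5-bromo-2-methylpent-2-ene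
Product: 15 1-[6-(2,2-dimethyl-2H-chromen-7-yl)-5-(methoxymethoxy)-4-oxo-4H-pyran-2-yl]-5-methylhex-4-en-1-one, via (4-methylpent-3-en-1-yl)magnesium bromide 14 (not isolated)
Conditions: 13, Mg, THF, rt; then 12, THF, −78 to −40 °C; aq. NH4Cl
Reagents that add atoms: none
Why: Weinreb ketone synthesis; at low temperature the amide carbonyl is far more electrophilic than the vinylogous-ester carbonyl of the pyranone, and the magnesium chelate stops the addition at the ketone stage.

Step 10
Reactants: 15 1-[6-(2,2-dimethyl-2H-chromen-7-yl)-5-(methoxymethoxy)-4-oxo-4H-pyran-2-yl]-5-methylhex-4-en-1-one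
Product: 17 2-diazo-1-[6-(2,2-dimethyl-2H-chromen-7-yl)-5-(methoxymethoxy)-4-oxo-4H-pyran-2-yl]-5-methylhex-4-en-1-one, via trifluoroacetyl diketone 16 (not isolated)
Conditions: LiHMDS, THF, −78 °C; CF3CO2CH2CF3; aq. NH4Cl; then MsN3, Et3N, H2O (1 equiv), MeCN, rt, in the dark
Reagents that add atoms: methanesulfonyl azide, CS(=O)(=O)N=[N+]=[N-]
Why: Detrifluoroacetylative diazo transfer (a Regitz-type transfer to a ketone activated in situ); the kinetic enolate is C-trifluoroacetylated, and the sulfonyl azide then delivers N2 with loss of the trifluoroacetyl group, a sequence established for base-sensitive ketones with a substituted α-carbon.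

Step 11
Reactants: 18 1-bromo-3-methylbut-2-ene; 19 ethynylmagnesium bromide
Product: 20 5-methylhex-4-en-1-yne
Conditions: CuCl (10 mol %), THF, 0 to 40 °C; isolation by careful distillation
Reagents that add atoms: none
Why: Copper-catalysed allylic substitution by an alkynyl Grignard reagent; attack at the unhindered primary carbon of the prenyl system should give the linear skipped enyne.

Step 12
Reactants: 20 5-methylhex-4-en-1-yne
Product: 23 triisopropyl[(5-methylhex-4-en-1-yn-1-yl)oxy]silane, via lithium acetylide 21 (not isolated), via lithium ynolate 22 (not isolated)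
Conditions: LiHMDS (2.2 equiv), THF, −78 °C; t-BuOOH (1.0 equiv, anhydrous), −78 to 0 °C; then iPr3SiOTf, −78 to 0 °C
Reagents that add atoms: tert-butyl hydroperoxide, CC(C)(C)OO; triisopropylsilyl trifluoromethanesulfonate, CC(C)[Si](OS(=O)(=O)C(F)(F)F)(C(C)C)C(C)C
Why: Electrophilic oxygenation of the lithium acetylide by lithium tert-butyl peroxide gives the ynolate, which the bulky silyl triflate traps on oxygen (acetylide oxidation/O-silylation route to siloxyalkynes); LiHMDS is too weak a base to deprotonate the skipped CH2.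

Step 13
Reactants: 17 2-diazo-1-[6-(2,2-dimethyl-2H-chromen-7-yl)-5-(methoxymethoxy)-4-oxo-4H-pyran-2-yl]-5-methylhex-4-en-1-one; 23 triisopropyl[(5-methylhex-4-en-1-yn-1-yl)oxy]silane
Product: 28 5-hydroxy-3-(methoxymethoxy)-6,8-bis(3-methylbut-2-en-1-yl)-2-(2,2-dimethyl-2H-chromen-7-yl)-7-[(triisopropylsilyl)oxy]-4H-chromen-4-one, via pyranonyl prenyl ketene 24 (not isolated), via siloxycyclobutenone 25 (not isolated), via dienylketene 26 (not isolated), via cyclohexadienone tautomer 27 (not isolated)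
Conditions: 23 (1.5 equiv), hν (LED, 420–450 nm), degassed ClCH2CH2Cl, rt; then 80 °C
Reagents that add atoms: none
Why: Proposed new method: light of 420–450 nm, absorbed only by the diazo ketone so that the photochromic 2H-chromene and the flavone chromophore stay unexcited, should expel N2 with Wolff shift of the pyranonyl group (C8–C8a) to ketene 24, which the polarized siloxyalkyne 23 traps in a (2+2) cycloaddition, its carbon remote from oxygen attacking the ketene carbonyl (C5–C6) and its siloxy carbon bonding to the ketene α-carbon (C7–C8) to give cyclobutenone 25. At 80 °C 25 should open by reversible 4π conrotatory cleavage to dienylketene 26, and ring A then closes by a thermal 6π disrotatory electrocyclization between the ketene carbon and the pyranone C3–H carbon (C4a–C5), after which dienone 27 tautomerizes to the hydrogen-bonded C5 phenol. The closest known reaction type is the Danheiser benzannulation of aryl and heteroaryl α-diazo ketones with siloxyalkynes; the new elements are a 4-pyranone C2=C3 bond as the vinyl unit and an alkyl-substituted diazo carbon. No stereocenter is created, because the quaternary carbon of racemic 25 becomes the aromatic C8. The step needs the siloxy carbon next to C8 and closure at C4a only, and the substrate secures both: the ynol ether polarization fixes the (2+2) orientation, the ketene-bearing pyranone carbon has the ring oxygen as its only other ring neighbour, and the reversible ring opening returns the unproductive olefin isomer of 26 to 25.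

Step 14
Reactants: 28 5-hydroxy-3-(methoxymethoxy)-6,8-bis(3-methylbut-2-en-1-yl)-2-(2,2-dimethyl-2H-chromen-7-yl)-7-[(triisopropylsilyl)oxy]-4H-chromen-4-one
Product: 29 3,5-dihydroxy-6,8-bis(3-methylbut-2-en-1-yl)-2-(2,2-dimethyl-2H-chromen-7-yl)-7-[(triisopropylsilyl)oxy]-4H-chromen-4-one
Conditions: HCl (3 M aq.), MeOH/THF, rt
Reagents that add atoms: none
Why: Acid-catalysed acetal exchange removes the enolic methoxymethyl ether next to the C4 carbonyl; doing this while the C7 oxygen is still silylated should keep the two flanking prenyl groups from cyclizing onto it.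

Step 15
Reactants: 29 3,5-dihydroxy-6,8-bis(3-methylbut-2-en-1-yl)-2-(2,2-dimethyl-2H-chromen-7-yl)-7-[(triisopropylsilyl)oxy]-4H-chromen-4-one
Product: 30 target
Conditions: Bu4NF (1.2 equiv), AcOH (1.2 equiv), THF, 0 °C
Reagents that add atoms: none
Why: Fluoride-mediated desilylation of the aryl silyl ether, driven by Si–F bond formation and the good phenoxide leaving group para to the C4 carbonyl; the acetic acid buffer protects the free flavonol from base.

**Compound list**

1 | 4-bromo-2-hydroxybenzaldehyde | O=Cc1ccc(Br)cc1O | starting material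
2 | (2-methylprop-1-en-1-yl)magnesium bromide | CC(C)=C[Mg]Br | starting material
3 | 5-bromo-2-(1-hydroxy-3-methylbut-2-en-1-yl)phenol (racemic) | CC(C)=CC(O)c1ccc(Br)cc1O | intermediate
4 | 3-bromo-6-(3-methylbut-2-en-1-ylidene)cyclohexa-2,4-dien-1-one (o-quinone methide) | O=C1C=C(Br)C=CC1=CC=C(C)C | intermediate
5 | 7-bromo-2,2-dimethyl-2H-chromene | CC1(C)C=Cc2ccc(Br)cc2O1 | intermediate
6 | 2-(2,2-dimethyl-2H-chromen-7-yl)-4,4,5,5-tetramethyl-1,3,2-dioxaborolane | CC1(C)C=Cc2ccc(B3OC(C)(C)C(C)(C)O3)cc2O1 | intermediate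
7 | comenic acid (5-hydroxy-4-oxo-4H-pyran-2-carboxylic acid) | O=C(O)c1cc(=O)c(O)co1 | starting material
8 | methyl 5-hydroxy-4-oxo-4H-pyran-2-carboxylate | COC(=O)c1cc(=O)c(O)co1 | intermediate
9 | methyl 6-bromo-5-hydroxy-4-oxo-4H-pyran-2-carboxylate | COC(=O)c1cc(=O)c(O)c(Br)o1 | intermediate
10 | methyl 6-bromo-5-(methoxymethoxy)-4-oxo-4H-pyran-2-carboxylate | COC(=O)c1cc(=O)c(OCOC)c(Br)o1 | intermediate
11 | methyl 6-(2,2-dimethyl-2H-chromen-7-yl)-5-(methoxymethoxy)-4-oxo-4H-pyran-2-carboxylate | COC(=O)c1cc(=O)c(OCOC)c(-c2ccc3c(c2)OC(C)(C)C=C3)o1 | intermediate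
12 | 6-(2,2-dimethyl-2H-chromen-7-yl)-N-methoxy-5-(methoxymethoxy)-N-methyl-4-oxo-4H-pyran-2-carboxamide | CON(C)C(=O)c1cc(=O)c(OCOC)c(-c2ccc3c(c2)OC(C)(C)C=C3)o1 | intermediate
13 | 5-bromo-2-methylpent-2-ene | CC(C)=CCCBr | starting material
14 | (4-methylpent-3-en-1-yl)magnesium bromide | CC(C)=CCC[Mg]Br | intermediate
15 | 1-[6-(2,2-dimethyl-2H-chromen-7-yl)-5-(methoxymethoxy)-4-oxo-4H-pyran-2-yl]-5-methylhex-4-en-1-one | CC(C)=CCCC(=O)c1cc(=O)c(OCOC)c(-c2ccc3c(c2)OC(C)(C)C=C3)o1 | intermediate
16 | 1-[6-(2,2-dimethyl-2H-chromen-7-yl)-5-(methoxymethoxy)-4-oxo-4H-pyran-2-yl]-4,4,4-trifluoro-2-(3-methylbut-2-en-1-yl)butane-1,3-dione (racemic) | CC(C)=CCC(C(=O)C(F)(F)F)C(=O)c1cc(=O)c(OCOC)c(-c2ccc3c(c2)OC(C)(C)C=C3)o1 | intermediate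
17 | 2-diazo-1-[6-(2,2-dimethyl-2H-chromen-7-yl)-5-(methoxymethoxy)-4-oxo-4H-pyran-2-yl]-5-methylhex-4-en-1-one | CC(C)=CCC(=[N+]=[N-])C(=O)c1cc(=O)c(OCOC)c(-c2ccc3c(c2)OC(C)(C)C=C3)o1 | intermediate
18 | 1-bromo-3-methylbut-2-ene | CC(C)=CCBr | starting material
19 | ethynylmagnesium bromide | C#C[Mg]Br | starting material
20 | 5-methylhex-4-en-1-yne | CC(C)=CCC#C | intermediate
21 | (5-methylhex-4-en-1-yn-1-yl)lithium | CC(C)=CCC#C[Li] | intermediate
22 | lithium 5-methylhex-4-en-1-yn-1-olate | CC(C)=CCC#C[O-].[Li+] | intermediate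
23 | triisopropyl[(5-methylhex-4-en-1-yn-1-yl)oxy]silane | CC(C)=CCC#CO[Si](C(C)C)(C(C)C)C(C)C | intermediate
24 | 2-[6-(2,2-dimethyl-2H-chromen-7-yl)-5-(methoxymethoxy)-4-oxo-4H-pyran-2-yl]-5-methylhexa-1,4-dien-1-one (ketene) | CC(C)=CCC(=C=O)c1cc(=O)c(OCOC)c(-c2ccc3c(c2)OC(C)(C)C=C3)o1 | intermediate
25 | 2,4-bis(3-methylbut-2-en-1-yl)-4-[6-(2,2-dimethyl-2H-chromen-7-yl)-5-(methoxymethoxy)-4-oxo-4H-pyran-2-yl]-3-[(triisopropylsilyl)oxy]cyclobut-2-en-1-one (racemic) | O=C1C(CC=C(C)C)=C(O[Si](C(C)C)(C(C)C)C(C)C)C1(CC=C(C)C)c2cc(=O)c(OCOC)c(-c3ccc4c(c3)OC(C)(C)C=C4)o2 | intermediate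
26 | (E)-2,4-bis(3-methylbut-2-en-1-yl)-4-[6-(2,2-dimethyl-2H-chromen-7-yl)-5-(methoxymethoxy)-4-oxo-4H-pyran-2-yl]-3-[(triisopropylsilyl)oxy]buta-1,3-dien-1-one (dienylketene; ketenyl carbon cis to the pyranonyl group) | O=C=C(CC=C(C)C)/C(O[Si](C(C)C)(C(C)C)C(C)C)=C(/CC=C(C)C)c1cc(=O)c(OCOC)c(-c2ccc3c(c2)OC(C)(C)C=C3)o1 | intermediate
27 | 3-(methoxymethoxy)-6,8-bis(3-methylbut-2-en-1-yl)-2-(2,2-dimethyl-2H-chromen-7-yl)-7-[(triisopropylsilyl)oxy]-4aH-chromene-4,5-dione (racemic) | O=C1C(CC=C(C)C)=C(O[Si](C(C)C)(C(C)C)C(C)C)C(CC=C(C)C)=C2OC(-c3ccc4c(c3)OC(C)(C)C=C4)=C(OCOC)C(=O)C12 | intermediate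
28 | 5-hydroxy-3-(methoxymethoxy)-6,8-bis(3-methylbut-2-en-1-yl)-2-(2,2-dimethyl-2H-chromen-7-yl)-7-[(triisopropylsilyl)oxy]-4H-chromen-4-one | CC(C)=CCc1c(O[Si](C(C)C)(C(C)C)C(C)C)c(CC=C(C)C)c2oc(-c3ccc4c(c3)OC(C)(C)C=C4)c(OCOC)c(=O)c2c1O | intermediate
29 | 3,5-dihydroxy-6,8-bis(3-methylbut-2-en-1-yl)-2-(2,2-dimethyl-2H-chromen-7-yl)-7-[(triisopropylsilyl)oxy]-4H-chromen-4-one | CC(C)=CCc1c(O[Si](C(C)C)(C(C)C)C(C)C)c(CC=C(C)C)c2oc(-c3ccc4c(c3)OC(C)(C)C=C4)c(O)c(=O)c2c1O | intermediate
30 | 3,5,7-trihydroxy-6,8-bis(3-methylbut-2-en-1-yl)-2-(2,2-dimethyl-2H-chromen-7-yl)-4H-chromen-4-one | CC(C)=CCc1c(O)c(CC=C(C)C)c2oc(-c3ccc4c(c3)OC(C)(C)C=C4)c(O)c(=O)c2c1O | target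

**Step count and risks**

Total step count: 15. Longest linear sequence: 10 steps (7 to 30 through steps 4–10 and 13–15).

Steps most likely to fail:

1. Step 13 (bears the new-method label). Several processes could divert it:
   - The diazo ketone may lose N2 from the conformer that cannot rearrange in concert, so that the free carbene undergoes a 1,2-hydrogen shift to a dienone instead of the Wolff shift.
   - The ketene may dimerize or be trapped too slowly.
   - The 6π closure onto the pyranone carbon may be slow enough for the dienylketene to be consumed by hydrogen shift.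
   - Residual absorption by the chromene may open ring D.

   Fallback (known chalcone chemistry), setting out from bromide 5 and prenyl bromide 18 and coming back at target 30. Bromine–lithium exchange on 5 (n-BuLi, THF, −78 °C) and formylation with DMF should give 2,2-dimethyl-2H-chromene-7-carbaldehyde F1. Commercial 1-(2,4,6-trihydroxyphenyl)ethanone is C-prenylated twice with 18 (aq. KOH, 0 °C) to 1-[2,4,6-trihydroxy-3,5-bis(3-methylbut-2-en-1-yl)phenyl]ethanone F2. MOMCl/iPr2NEt then protects all but the chelated hydroxyl to give 1-[2-hydroxy-4,6-bis(methoxymethoxy)-3,5-bis(3-methylbut-2-en-1-yl)phenyl]ethanone F3. Claisen–Schmidt condensation of F3 with F1 (KOH, EtOH) gives (E)-3-(2,2-dimethyl-2H-chromen-7-yl)-1-[2-hydroxy-4,6-bis(methoxymethoxy)-3,5-bis(3-methylbut-2-en-1-yl)phenyl]prop-2-en-1-one F4. Algar–Flynn–Oyamada oxidation (H2O2, NaOH, MeOH, 0 °C) closes ring C to 3-hydroxy-5,7-bis(methoxymethoxy)-6,8-bis(3-methylbut-2-en-1-yl)-2-(2,2-dimethyl-2H-chromen-7-yl)-4H-chromen-4-one F5. HCl in MeOH removes both methoxymethyl groups and delivers 30.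

2. Step 9. The Grignard reagent may add to the pyranone (1,2 at the C4 carbonyl or in conjugate fashion at C2/C6) in competition with the Weinreb amide, or the pyranone may ring-open under the basic magnesium species.

   Fallback, setting out from ester 11 and Grignard reagent 14 and coming back at ketone 15; it replaces the hard nucleophile by a palladium-catalysed acylation of an organozinc. Mild saponification of 11 (LiOH, THF/H2O, 0 °C) should give 6-(2,2-dimethyl-2H-chromen-7-yl)-5-(methoxymethoxy)-4-oxo-4H-pyran-2-carboxylic acid F6. Coupling with ethanethiol (EDC·HCl, DMAP, CH2Cl2) gives S-ethyl 6-(2,2-dimethyl-2H-chromen-7-yl)-5-(methoxymethoxy)-4-oxo-4H-pyran-2-carbothioate F7. Transmetalation of 14 with ZnCl2 gives (4-methylpent-3-en-1-yl)zinc chloride F8, and Fukuyama coupling of F7 with F8 (PdCl2(PPh3)2, toluene/THF, rt) gives 15, since the organozinc does not attack the pyranone.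

3. Step 12. Oxygen transfer from the peroxide to the acetylide may stall, the doubly activated CH2 of the skipped enyne may be deprotonated so that the chain isomerizes to an allene or a conjugated enyne, or the sensitive siloxyalkyne may be lost on purification.

   Fallback, setting out from prenyl bromide 18 and coming back at lithium ynolate 22; it avoids the enyne altogether. The lithium enolate of ethyl acetate (LiN(iPr)2, THF, −78 °C) is alkylated with 18 to ethyl 5-methylhex-4-enoate F9. Two rounds of enolization (LiHMDS) and bromination with BrCF2CF2Br give ethyl 2,2-dibromo-5-methylhex-4-enoate F10. t-BuLi (4 equiv, THF, −78 to 0 °C) should convert F10 by double bromine–lithium exchange and loss of ethoxide into 22, which is silylated with iPr3SiOTf as in step 12 to give 23.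

**Further compounds**

F1 | step 13 | 2,2-dimethyl-2H-chromene-7-carbaldehyde | CC1(C)C=Cc2ccc(C=O)cc2O1
F2 | step 13 | 1-[2,4,6-trihydroxy-3,5-bis(3-methylbut-2-en-1-yl)phenyl]ethanone | CC(=O)c1c(O)c(CC=C(C)C)c(O)c(CC=C(C)C)c1O
F3 | step 13 | 1-[2-hydroxy-4,6-bis(methoxymethoxy)-3,5-bis(3-methylbut-2-en-1-yl)phenyl]ethanone | CC(=O)c1c(O)c(CC=C(C)C)c(OCOC)c(CC=C(C)C)c1OCOC
F4 | step 13 | (E)-3-(2,2-dimethyl-2H-chromen-7-yl)-1-[2-hydroxy-4,6-bis(methoxymethoxy)-3,5-bis(3-methylbut-2-en-1-yl)phenyl]prop-2-en-1-one | O=C(/C=C/c1ccc2c(c1)OC(C)(C)C=C2)c1c(O)c(CC=C(C)C)c(OCOC)c(CC=C(C)C)c1OCOC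
F5 | step 13 | 3-hydroxy-5,7-bis(methoxymethoxy)-6,8-bis(3-methylbut-2-en-1-yl)-2-(2,2-dimethyl-2H-chromen-7-yl)-4H-chromen-4-one | CC(C)=CCc1c(OCOC)c(CC=C(C)C)c2oc(-c3ccc4c(c3)OC(C)(C)C=C4)c(O)c(=O)c2c1OCOC
F6 | step 9 | 6-(2,2-dimethyl-2H-chromen-7-yl)-5-(methoxymethoxy)-4-oxo-4H-pyran-2-carboxylic acid | O=C(O)c1cc(=O)c(OCOC)c(-c2ccc3c(c2)OC(C)(C)C=C3)o1
F7 | step 9 | S-ethyl 6-(2,2-dimethyl-2H-chromen-7-yl)-5-(methoxymethoxy)-4-oxo-4H-pyran-2-carbothioate | CCSC(=O)c1cc(=O)c(OCOC)c(-c2ccc3c(c2)OC(C)(C)C=C3)o1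
F8 | step 9 | (4-methylpent-3-en-1-yl)zinc chloride | CC(C)=CCC[Zn]Cl
F9 | step 12 | ethyl 5-methylhex-4-enoate | CCOC(=O)CCC=C(C)C
F10 | step 12 | ethyl 2,2-dibromo-5-methylhex-4-enoate | CCOC(=O)C(Br)(Br)CC=C(C)C
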